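In percent of the E charged, the readings averaged Z 54.7 % and L 45.6 % in the alder run, and Z 66.3 % and L 33.5 % in the oak run.

| setting | alder | oak | flask |
|---|---|---|---|
| E | 0.24 M | 0.24 M | 0.24 M |
| X | 2.4 mM (in portions, 2) | 9.6 mM (in portions, 2) | 4.8 mM (in portions, 2) |
| remark | run made earlier; portions every 1.5 s | run made earlier; portions every 1.5 s | the portions of X follow each other after 1.5 s, the first at the start |
| time |  |  | 50 min |

| run | time / min | Z / % | L / % | E / % |
|---|---|---|---|---|
| alder | 10.0 | 56.4 | 45.1 | 1.9 |
| alder | 20.0 | 56.8 | 46.1 | 0 |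
| alder | 30.0 | 54.6 | 45.2 | 0 |
| alder | 40.0 | 54.1 | 46.6 | 0.2 |
| alder | 50.0 | 52.8 | 45.6 | 0 |
| alder | 60.0 | 53.7 | 45.1 | 0 |
| oak | 5.00 | 66.7 | 33.1 | 0.5 |
| oak | 8.00 | 65.1 | 35.1 | 0 |
| oak | 12.0 | 66.7 | 31.4 | 0 |
| oak | 20.0 | 67.8 | 35.3 | 0 |
| oak | 40.0 | 65.2 | 33.2 | 1.0 |
| oak | 60.0 | 66.4 | 32.9 | 0 |

(readings scatter by 1 percentage point)

- the earlier runs were read with a standard deviation of 1 percentage point
- in a conversion D counts as not yet reacted
- a reading or a percentage of Z counts all its forms, free or not
- the reaction counts as stopped when no species that holds the E changes by six tenths of a point or more over the second half of the time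

- at 50 min, what has stopped the reaction, if anything has (D counts as not reacted) (it is still moving / all of E has reacted / forward and back rates have come level / no working catalyst is left)
- how much Z there is at 50 min, in percent of the E charged
- how much L there is at 50 min, in percent of the E charged

I took as selectivity factor S the ratio Z/L of the averaged amounts, which is a ratio of amounts summed up over a run and not a ratio of rates at one moment: the readings gave 1.20 in alder and 1.98 in oak.

I first asked what an error in each given number would cost. Time cost little: E read 0 % at 20.0 min in alder and 0 % at 8.00 min in oak. The E charge and the portion interval stood as in both runs, so they gave no handle. The drift of Z in alder cost little: S from the alder readings after 30.0 min was 1.17, which moved my Z for the flask by 0.3 percentage points. The X charge cost more than that: a factor of 4.00 in X moved Z by 12 points. So I needed the order of the split in X, n, the slope of ln S against ln X between the runs, read as 0.361.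

S(flask) = S(alder) · (X(flask)/X(alder))^n = 1.54

Z = S/(1+S) = 60.6 %

The forecast said all of E has reacted, with Z 59.8 % and L 40 %: “I treat the reaction as finished”. Its Z stands 0.80 points below mine.

The flask gave all of E has reacted, with Z 60.2 % and L 39.8 %.

    2 X ⇌ G, settled at all times (K = 3600 M⁻¹)
    Q ⇌ Z, rate k2*(cs2 - [Z]) while solid is left; crystals form when [Z] > cs2 (solubility = 11.0 mM, k = 3.00 s⁻¹)
    E ⇌ D (K = 0.750, k = 0.0450 s⁻¹)
    X + D → X + L (k = 180 M⁻¹ s⁻¹)
    E + X → X + Z (k = 65.0 M⁻¹ s⁻¹)

The flask's S was 1.51. I carried it with n to the neighbouring flask, the same flask with X at 0.019 M: S = 2.49, so Z = 71.3 %. In that neighbouring flask the simulation stood at Z 72.1 % and L 27.9 %, with E 0 % at 50.0 min.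

Readings and results stem from a simulated flask with constants of no real substance; the scatter is artificial.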